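## Retrosynthetic overview

1. C3 is the only stereocentre. It is the carbinol carbon of divinyl carbinol (1). In the acetate (2) the two vinyl groups are enantiotopic, so a catalyst-controlled hydroboration of one of them breaks the mirror symmetry and gives the C1–C5 linchpin (S)-3 (Bpin on C1, OAc on C3, vinyl = C4–C5).
2. C5–C6 disconnection: 9-BBN hydroboration of the remaining vinyl group of 3, then B-alkyl Suzuki coupling with the (E)-styryl iodide made from 4-hydroxybenzaldehyde (4 → 5 → 6), gives 7.
3. C1–aryl disconnection: the alkyl–Bpin held in reserve in 7 is coupled with silylated 4-bromocatechol (8 → 9) to give 10; fluoride frees the three phenols to give target 11.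
4. No ring is constructed. Both benzene rings are bought intact; the chain is C1–C5 (from 1) plus C6–C7 (from 4).

Assumption: the sense of induction in the new symmetry-breaking step cannot be predicted with confidence, so the ligand antipode is fixed by one correlation experiment (see step 2).

## Route

**Step 1**
Reactants: 1, penta-1,4-dien-3-ol (divinyl carbinol)
Product: 2, penta-1,4-dien-3-yl acetate (achiral, Cs-symmetric)
Conditions: Ac2O (1.3 equiv), Et3N (1.5 equiv), DMAP (2 mol %), CH2Cl2, 0 °C → rt; distil
Reagents that add atoms: acetic anhydride, CC(=O)OC(C)=O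
Why: DMAP-catalysed O-acylation installs the target's acetate at the outset, where it also acts as the σ-acceptor that orients the metal in step 2; C3 is still prochiral.

**Step 2 (key step)**
Reactants: 2, penta-1,4-dien-3-yl acetate
Product: 3, (S)-5-(4,4,5,5-tetramethyl-1,3,2-dioxaborolan-2-yl)pent-1-en-3-yl acetate
Conditions: [Rh(cod)2]BF4 (2 mol %), chiral bisphosphine (BINAP as lead, 2.4 mol %; antipode chosen as below), catecholborane (1.3 equiv, slow addition), THF, −30 °C; then pinacol (2 equiv), rt; SiO2 (removes achiral bis-boronate)
Reagents that add atoms: catecholborane, B1Oc2ccccc2O1 (supplies B); pinacol, CC(C)(O)C(C)(C)O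
Why: Proposed new method: Rh-catalysed anti-Markovnikov hydroboration of allylic acetates and silyl ethers with catecholborane is known, and Rh binds such alkenes on the face anti to the allylic C–O bond (σ*C–O/π* mixing), so in 2 the pro-R and pro-S vinyl groups present opposite enantiofaces to the metal and a C2-symmetric chiral bisphosphine that discriminates alkene faces should select one vinyl group and thereby set C3; the minor enantiomer of 3 still carries the fast-reacting vinyl group and is preferentially drained to the achiral 1,5-bis-boronate (hence the excess borane), which raises the ee of 3 with conversion as in the Sharpless epoxidation of 1; closest known reaction types are Rh-catalysed hydroboration of allylic alcohol derivatives, Rh/Ir-catalysed desymmetrising hydroboration of meso alkenes, and Sharpless desymmetrisation of divinyl carbinol; the ligand antipode that gives (S)-3 is fixed once by converting an aliquot (NaBO3, then K2CO3/MeOH) to pent-4-ene-1,3-diol and comparing with the known (S)-diol.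

**Step 3**
Reactants: 4, 4-hydroxybenzaldehyde
Product: 5, 4-[(triisopropylsilyl)oxy]benzaldehyde
Conditions: TIPSCl (1.1 equiv), imidazole (2 equiv), DMF, rt
Reagents that add atoms: triisopropylsilyl chloride, CC(C)[Si](Cl)(C(C)C)C(C)C
Why: Imidazole-promoted O-silylation masks the phenol for the organochromium and Pd steps; TIPS is chosen over TBS for stability to the basic Suzuki conditions.

**Step 4**
Reactants: 5, 4-[(triisopropylsilyl)oxy]benzaldehyde
Product: 6, (E)-1-(2-iodoethenyl)-4-[(triisopropylsilyl)oxy]benzene
Conditions: CrCl2 (6 equiv), CHI3 (2 equiv), 1,4-dioxane/THF 6:1, 0 °C → rt, dark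
Reagents that add atoms: iodoform, IC(I)I
Why: Takai olefination: the gem-dichromium species from CHI3/CrCl2 adds to the aldehyde and eliminates to the (E)-iodoalkene (E-selective for aryl aldehydes, improved by dioxane).

**Step 5**
Reactants: 3, (S)-5-(Bpin)pent-1-en-3-yl acetate; 6, (E)-styryl iodide
Product: 7, (3S,6E)-1-(4,4,5,5-tetramethyl-1,3,2-dioxaborolan-2-yl)-7-{4-[(triisopropylsilyl)oxy]phenyl}hept-6-en-3-yl acetate
Conditions: 9-BBN (1.3 equiv), THF, 0 °C → rt until the alkene is consumed; then 3 M aq K3PO4 (3 equiv), 6 (1.05 equiv), PdCl2(dppf)·CH2Cl2 (5 mol %), AsPh3 (5 mol %), DMF, rt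
Reagents that add atoms: none (9-BBN leaves only H; C6–C7 come from reactant 6)
Why: 9-BBN adds anti-Markovnikov to the remaining vinyl group, and the B-alkyl-9-BBN undergoes B-alkyl Suzuki–Miyaura coupling at rt with retention of alkene geometry while the less Lewis-acidic pinacol boronate is not transmetalated; no allylic acetate is left when Pd(0) is added, and C3 is untouched.

**Step 6**
Reactants: 8, 4-bromobenzene-1,2-diol (4-bromocatechol)
Product: 9, 4-bromo-1,2-bis[(triisopropylsilyl)oxy]benzene
Conditions: TIPSCl (2.5 equiv), imidazole (5 equiv), DMF, 40 °C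
Reagents that add atoms: triisopropylsilyl chloride, CC(C)[Si](Cl)(C(C)C)C(C)C
Why: Double O-silylation prevents the catechol from chelating boron or Pd and from oxidising in the coupling.

**Step 7**
Reactants: 7, alkyl pinacol boronate; 9, silylated aryl bromide (1.2 equiv)
Product: 10, (3R,6E)-1-{3,4-bis[(triisopropylsilyl)oxy]phenyl}-7-{4-[(triisopropylsilyl)oxy]phenyl}hept-6-en-3-yl acetate
Conditions: Pd(OAc)2 (5 mol %), RuPhos (10 mol %), K3PO4 (3 equiv), toluene/H2O 10:1, 80 °C
Reagents that add atoms: none
Why: Suzuki–Miyaura coupling of a primary alkyl pinacol boronate with an aryl bromide, where the dialkylbiarylphosphine makes reductive elimination outrun β-hydride elimination; the acetate is not allylic, so Pd does not ionise it, and the descriptor changes from S to R only because the aryl-ethyl arm now outranks the alkenyl arm.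

**Step 8**
Reactants: 10, tris-TIPS ether
Product: 11, (3R,6E)-1-(3,4-dihydroxyphenyl)-7-(4-hydroxyphenyl)hept-6-en-3-yl acetate (target)
Conditions: TBAF (3.5 equiv), AcOH (4 equiv), THF, 0 °C → rt, degassed; pH 5 work-up
Reagents that add atoms: none
Why: Fluoride cleaves the three aryl silyl ethers; buffering with AcOH stops phenoxide from attacking the secondary acetate, and the alkene and C3 are unaffected.

## Compound list

1 | penta-1,4-dien-3-ol | C=CC(O)C=C | starting material
2 | penta-1,4-dien-3-yl acetate | CC(=O)OC(C=C)C=C | intermediate
3 | (S)-5-(pinacolboryl)pent-1-en-3-yl acetate | CC(=O)O[C@H](C=C)CCB1OC(C)(C)C(C)(C)O1 | intermediate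
4 | 4-hydroxybenzaldehyde | O=Cc1ccc(O)cc1 | starting material
5 | 4-[(triisopropylsilyl)oxy]benzaldehyde | O=Cc1ccc(O[Si](C(C)C)(C(C)C)C(C)C)cc1 | intermediate
6 | (E)-1-(2-iodoethenyl)-4-[(triisopropylsilyl)oxy]benzene | I/C=C/c1ccc(O[Si](C(C)C)(C(C)C)C(C)C)cc1 | intermediate
7 | (3S,6E)-1-(pinacolboryl)-7-[4-(TIPS-oxy)phenyl]hept-6-en-3-yl acetate | CC(=O)O[C@H](CC/C=C/c1ccc(O[Si](C(C)C)(C(C)C)C(C)C)cc1)CCB1OC(C)(C)C(C)(C)O1 | intermediate
8 | 4-bromobenzene-1,2-diol | Oc1ccc(Br)cc1O | starting material
9 | 4-bromo-1,2-bis[(triisopropylsilyl)oxy]benzene | Brc1ccc(O[Si](C(C)C)(C(C)C)C(C)C)c(O[Si](C(C)C)(C(C)C)C(C)C)c1 | intermediate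
10 | (3R,6E)-1-[3,4-bis(TIPS-oxy)phenyl]-7-[4-(TIPS-oxy)phenyl]hept-6-en-3-yl acetate | CC(=O)O[C@H](CC/C=C/c1ccc(O[Si](C(C)C)(C(C)C)C(C)C)cc1)CCc1ccc(O[Si](C(C)C)(C(C)C)C(C)C)c(O[Si](C(C)C)(C(C)C)C(C)C)c1 | intermediate
11 | (3R,6E)-1-(3,4-dihydroxyphenyl)-7-(4-hydroxyphenyl)hept-6-en-3-yl acetate | CC(=O)O[C@H](CC/C=C/c1ccc(O)cc1)CCc1ccc(O)c(O)c1 | target

## Step count and risks

Total steps: 8. Longest linear sequence: 5 (steps 1, 2, 5, 7, 8).

Steps most likely to fail:

1. **Step 2 (group-selective hydroboration).** The ee may be too low, or Rh may add the wrong way round or ionise the bis-allylic acetate. Fallback: break the symmetry of 1 by Sharpless asymmetric epoxidation (established for this diene), acetylate, and carry the epoxide as a masked vinyl group through the first hydroboration/Suzuki. Then deoxygenate the terminal epoxide (e.g. MeReO3/PPh3) to regenerate the second vinyl group for the other coupling.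
2. **Step 7 (alkyl–Bpin Suzuki coupling).** Transmetalation may be slow, and the acetate may partly hydrolyse under hot aqueous base. Fallback: reverse the polarity at C1. Oxidise the C–B bond to the primary alcohol, convert it to the iodide, and join it to 9 by Ni-catalysed reductive cross-electrophile coupling (Zn or Mn, no base, no organoboron).
3. **Step 5 (9-BBN hydroboration and boron-selective coupling).** Internal hydroboration next to the acetate, or erosion of alkene geometry from impure 6, would lower the yield. Fallback: couple the 9-BBN adduct with vinyl bromide to give the but-3-enyl chain, then form the styrene by (E)-selective cross-metathesis with 4-[(triisopropylsilyl)oxy]styrene (Ru–NHC catalyst). This also removes the Takai step.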